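Read as a power, an apparent order of 0.5 in salt in the second phase promises a factor of 1.41 on a doubled charge. But an order is a slope at one charge, and the rate of a carrier going round bends away from that slope.

| flask | starting material | salt in the second phase | spent carrier | added ligand | remark | volume of the second phase over the first |
|---|---|---|---|---|---|---|
| autumn | 0.012 M | 0.048 M | 0.12 mM | 34 µM | run made earlier |  |
| midnight | 0.012 M | 0.048 M | 0.12 mM | 130 µM | run made earlier |  |
| winter | 0.012 M | 0.048 M | 0.24 mM | 67 µM | run made earlier |  |
| flask | 0.012 M | 0.0480 M | 0.12 mM | 67 µM |  | 2.0 |

| run | time / min | target / % | starting material / % |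
|---|---|---|---|
| autumn | 4.00 | 5.0 | 94.4 |
| autumn | 6.00 | 8.6 | 91.6 |
| autumn | 10.0 | 12.8 | 87.6 |
| autumn | 20.0 | 24.0 | 75.9 |
| autumn | 30.0 | 32.4 | 68.1 |
| autumn | 50.0 | 46.1 | 54.4 |
| midnight | 3.00 | 4.4 | 96.0 |
| midnight | 10.0 | 12.0 | 87.9 |
| midnight | 15.0 | 16.1 | 83.3 |
| midnight | 25.0 | 24.7 | 74.9 |
| midnight | 40.0 | 36.9 | 62.5 |
| midnight | 50.0 | 43.0 | 57.4 |
| winter | 10.0 | 24.0 | 76.8 |
| winter | 20.0 | 38.7 | 61.3 |
| winter | 30.0 | 50.8 | 49.8 |
| winter | 40.0 | 59.3 | 40.3 |
| winter | 50.0 | 66.4 | 35.3 |

(standard deviation of a reading: 0.5 percentage points)

- in the second phase: salt in the second phase, spent salt in the second phase; everything else is in the first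
- charges count per volume of the first phase; a concentration in a rate is the amount of a species over the volume of its own phase; every rate counts per litre of the first phase
- candidate steps: spent carrier + salt in the second phase <-> fresh carrier + spent salt in the second phase; starting material + fresh carrier -> target + spent carrier; added ligand + fresh carrier <-> idle complex
- the earlier runs hold the two phases in the same ratio of volumes as the flask asked about
- no earlier run changes the charge of salt in the second phase; that part of a forecast is a guess

1. apparent order in salt in the second phase when 10 % of the starting material are converted (percent change of the rate of making target for one percent more salt in the second phase charged)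
2. factor on the rate of making target when 10 % of the starting material are converted if salt in the second phase is charged twice over

We build the flask up one process at a time, in fractions of the charge. Take the main step by itself, starting material meeting fresh carrier, with the carrier kept fresh: salt in the second phase plays no part, so the order is 0 and the factor 1. Now add regeneration of spent carrier. A round then lasts the wait in the main step plus the regeneration wait, and the rate goes as the inverse of that sum. Let w be the regeneration wait's share of the round. One percent more salt in the second phase shortens the round by w percent, and that w is the order. A doubled charge cuts the round to 1 − w/2, so the factor is 2/(2 − w). At w = 1, regeneration is the rate-limiting step and the factor is 2.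

Then comes the rest. The back step with spent salt in the second phase lengthens the regeneration side and raises w. Added ligand, tying fresh carrier up as idle complex, lengthens the other side and lowers w, though target at 10.0 min falls just from 12.8 % in the autumn run to 12.0 % in the midnight run, as ligand goes from 34 µM to 130 µM. No earlier run varies salt in the second phase, so our w is a guess: we commit to 0.5, which gives 1.33, the doubling factor at an even split.

The forecast gives order 0.6 and factor 1.43, above ours, and grants that “the runs cannot separate regeneration from the reaction step”.

The flask gives order 0.53 and factor 1.36, which is 1.02 times our 1.33.

spent carrier + salt in the second phase ⇌ fresh carrier + spent salt in the second phase (K = 0.0920, k = 130 L mol⁻¹ min⁻¹); starting material + fresh carrier → target + spent carrier (k = 280 L mol⁻¹ min⁻¹); added ligand + fresh carrier ⇌ idle complex, settled at all times (K = 3900 L mol⁻¹) After 8.00 min, with 10.3 % target made, the flask holds 51.4 % of its catalyst as spent carrier. Taken as w, that share gives a doubling factor of 1.35.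

The runs were computed from invented constants.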